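**Retrosynthetic overview**
1. The 18-membered target 28 comes from a last-step enantioselective [1,2]-Wittig ring contraction of the 19-membered dibenzyl ether 25. ArB–CH2–O–CH2–ArC becomes ArB–CH(OH)–CH2–ArC, so the C–C bond and the (S)-carbinol form together.
2. 25 comes from 24 by deprotection. 24 comes from seco-diol 21 by macro-Williamson closure, in which either CH2OH may serve as the electrophile.
3. 21 comes from a B-alkyl Suzuki union of A–B bromide 10 with C–D styrene 18. The same 9-BBN charge reduces both CHO groups.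
4. 10 comes from SNAr of 4 (1 + DMF) with 9 (4-bromophenol: Duff, double Dakin, orthoformate). 18 comes from SNAr of 15 on 14 (2-fluorophenol: MOM, metalation/DMF), then vinylation.
5. Ring order: the four benzene rings are bought; a temporary benzodioxole forms in step 4; the 19-membered ring forms in step 11; it contracts to 18 members in step 13.

Ring labels: A is the trioxygenated ring, B the para-linked ring, C the 1,2,3-trisubstituted ring with one OH, and D the meta-linked ring. The stereocentre of the target is (S). The acetal carbon of the orthoformate group is racemic in 9, 10 and 20–24, and it is removed in step 12.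

Assumption: the sense of induction of the bis(oxazoline) ligand on this new substrate class cannot be known beforehand. The (S,S)-ligand is written, and its equally available (R,R)-antipode is used if the first run gives the (R)-alcohol.

**Step 1**
Reactants: 1 1-bromo-4-fluorobenzene; 2 N,N-dimethylformamide
Product: 4 4-fluorobenzaldehyde, via 4-fluorophenylmagnesium bromide 3 (not isolated)
Conditions: Mg, cat. I2, THF, reflux; 2, 0 °C to rt; 1 M HCl
Reagents that add atoms: none
Why: Grignard formation at C–Br (C–F is inert to Mg) followed by Bouveault-type formylation with DMF.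

**Step 2**
Reactants: 5 4-bromophenol
Product: 6 5-bromo-2-hydroxybenzene-1,3-dicarbaldehyde
Conditions: HMTA (4 equiv), TFA, reflux, 24 h; 4 M HCl, rt
Reagents that add atoms: hexamethylenetetramine C1N2CN3CN1CN(C2)C3; water O
Why: Duff formylation; the free phenol sends both iminium attacks to its two open ortho positions because para is blocked by Br.

**Step 3**
Reactants: 6 5-bromo-2-hydroxybenzene-1,3-dicarbaldehyde
Product: 8 5-bromobenzene-1,2,3-triol, via bis(formate) ester 7 (not isolated)
Conditions: 30% H2O2 (2.4 equiv), NaOH (3 equiv), THF–H2O, 0 °C, N2; 2 M HCl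
Reagents that add atoms: hydrogen peroxide OO
Why: Double Dakin oxidation; each hydroperoxide adduct undergoes a 1,2-aryl shift from C to O assisted by the ortho-phenoxide, the formates are saponified in situ, and cold, air-free handling avoids autoxidation of the triol.

**Step 4**
Reactants: 8 5-bromobenzene-1,2,3-triol
Product: 9 6-bromo-2-ethoxy-1,3-benzodioxol-4-ol
Conditions: HC(OEt)3 (1.5 equiv), cat. sulfonic acid resin, toluene, reflux (EtOH removed)
Reagents that add atoms: triethyl orthoformate CCOC(OCC)OCC
Why: Acid-catalysed transorthoesterification; only two neighbouring OH groups can close the five-membered ring, so exactly one outer OH of the symmetric triol stays free (the new acetal carbon is racemic and is deleted in step 12).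

**Step 5**
Reactants: 9 6-bromo-2-ethoxy-1,3-benzodioxol-4-ol; 4 4-fluorobenzaldehyde
Product: 10 4-[(6-bromo-2-ethoxy-1,3-benzodioxol-4-yl)oxy]benzaldehyde
Conditions: K2CO3, DMF, 110 °C
Reagents that add atoms: none
Why: SNAr through the Meisenheimer complex para to CHO; the ArBr and the base-stable orthoester are untouched.

**Step 6**
Reactants: 11 2-fluorophenol
Product: 12 1-fluoro-2-(methoxymethoxy)benzene
Conditions: NaH, MOMCl, THF, 0 °C to rt
Reagents that add atoms: chloromethyl methyl ether COCCl
Why: Williamson-type O-alkylation of the phenoxide gives a base-stable, mildly acid-labile acetal.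

**Step 7**
Reactants: 12 1-fluoro-2-(methoxymethoxy)benzene; 2 N,N-dimethylformamide
Product: 14 2-fluoro-3-(methoxymethoxy)benzaldehyde, via 2-fluoro-3-(methoxymethoxy)phenyllithium 13 (not isolated)
Conditions: n-BuLi, PMDTA, THF, −78 °C; 2, −78 to 0 °C; H2O
Reagents that add atoms: none
Why: Acidity-controlled ortho-metalation; PMDTA saturates lithium and switches off OMOM coordination, so the most acidic H next to F is removed and then formylated with DMF.

**Step 8**
Reactants: 14 2-fluoro-3-(methoxymethoxy)benzaldehyde; 15 3-bromophenol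
Product: 16 2-(3-bromophenoxy)-3-(methoxymethoxy)benzaldehyde
Conditions: K2CO3, DMF, 120 °C
Reagents that add atoms: none
Why: SNAr of the fluoride activated by the ortho-CHO; MOM and ArBr are stable to carbonate.

**Step 9**
Reactants: 16 2-(3-bromophenoxy)-3-(methoxymethoxy)benzaldehyde; 17 potassium vinyltrifluoroborate
Product: 18 2-(3-ethenylphenoxy)-3-(methoxymethoxy)benzaldehyde
Conditions: PdCl2(dppf) (3 mol %), Cs2CO3 (3 equiv), THF–H2O 9:1, 80 °C
Reagents that add atoms: none
Why: Suzuki–Miyaura vinylation with a trifluoroborate, which tolerates the aldehyde and the acetal.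

**Step 10**
Reactants: 18 2-(3-ethenylphenoxy)-3-(methoxymethoxy)benzaldehyde; 10 4-[(6-bromo-2-ethoxy-1,3-benzodioxol-4-yl)oxy]benzaldehyde
Product: 21 seco-diol [4-({2-ethoxy-6-[2-(3-{2-(hydroxymethyl)-6-(methoxymethoxy)phenoxy}phenyl)ethyl]-1,3-benzodioxol-4-yl}oxy)phenyl]methanol, via B-alkyl O-boryl bis(9-BBN) adduct 19 (not isolated), via O-(9-BBN) borinate of the reduced bromide 20 (not isolated)
Conditions: 9-BBN (3.3 equiv), THF, 0 °C to rt; then 3 M aq K3PO4, PdCl2(dppf) (5 mol %), DMF, 60 °C
Reagents that add atoms: none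
Why: 9-BBN hydroborates the styrene anti-Markovnikov and reduces both ArCHO groups in the same flask, the B-alkyl Suzuki–Miyaura coupling then forms the saturated ArD–CH2CH2–ArA bridge directly, and the borinates hydrolyse in the aqueous base.

**Step 11**
Reactants: 21 seco-diol
Product: 24 protected 19-membered macrocyclic dibenzyl ether (ring A catechol as cyclic ethyl orthoformate; ring C OH as MOM ether), via ring-B monotosylate 22 (not isolated), via ring-C monotosylate 23 (not isolated)
Conditions: slow co-addition of 21 and TsCl (1.0 equiv) to NaH (5 equiv), THF, 60 °C, ≤2 mM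
Reagents that add atoms: none
Why: One-pot monotosylation and intramolecular Williamson etherification; either monotosylate closes to the same ether, so the two CH2OH groups need no differentiation, and pseudo-high dilution keeps bis-tosylation and oligomers low.

**Step 12**
Reactants: 24 protected 19-membered macrocyclic dibenzyl ether
Product: 25 19-membered macrocyclic dibenzyl ether triphenol
Conditions: 3 M aq HCl–THF 1:3, 45 °C, Ar
Reagents that add atoms: none
Why: Acid hydrolysis of the two acetal-type groups (MOM and orthoformate); this is done before the acid-labile secondary benzylic alcohol exists, and the primary dibenzyl ether survives aqueous HCl of this strength.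

**Step 13**
Reactants: 25 19-membered macrocyclic dibenzyl ether triphenol
Product: 28 target (S)-carbinol CNP0356934.1, via trilithium triphenoxide 26 (not isolated), via ring-B alpha-lithio ether 27 (not isolated)
Conditions: n-BuLi (3.0 equiv), THF, −78 °C; then t-BuLi·L* (1.5 equiv, premixed in Et2O), −78 to −40 °C; sat. aq NH4Cl [L* = (4S,4'S)-2,2'-(pentane-3,3-diyl)bis(4-isopropyl-4,5-dihydro-1,3-oxazole)]
Reagents that add atoms: none
Why: Proposed new method: phenoxide-gated, ligand-controlled [1,2]-Wittig ring contraction of a macrocyclic dibenzyl ether; the three ArOLi groups made first serve as traceless protection and as the regiochemical switch, because the O– on ring C (meta to its CH2) loads the same ortho/para carbons that a ring-C benzylic anion would need, so only the ring-B CH2 is deprotonated by t-BuLi; the bis(oxazoline)-bound base removes its pro-R hydrogen to give (R)-27, the O–CH2(ring C) bond then breaks homolytically to a lithium ketyl/benzyl radical pair that the rest of the ring keeps together, and recombination with inversion at the carbanion carbon makes the new C–C bond, shrinks the ring from 19 to 18 atoms and sets (S); the closest known reaction types are the t-BuLi/chiral bis(oxazoline)-mediated enantioselective [1,2]-Wittig rearrangement of acyclic dibenzyl ether and Wittig ring contractions of smaller cyclic ethers, neither of which has been shown on a macrocycle or on free phenoxides.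

**Compound list**
1 | 1-bromo-4-fluorobenzene | Fc1ccc(Br)cc1 | starting material
2 | N,N-dimethylformamide | CN(C)C=O | starting material
3 | 4-fluorophenylmagnesium bromide | Fc1ccc([Mg]Br)cc1 | intermediate
4 | 4-fluorobenzaldehyde | O=Cc1ccc(F)cc1 | intermediate
5 | 4-bromophenol | Oc1ccc(Br)cc1 | starting material
6 | 5-bromo-2-hydroxybenzene-1,3-dicarbaldehyde | O=Cc1cc(Br)cc(C=O)c1O | intermediate
7 | 5-bromo-2-hydroxybenzene-1,3-diyl diformate | O=COc1cc(Br)cc(OC=O)c1O | intermediate
8 | 5-bromobenzene-1,2,3-triol | Oc1cc(Br)cc(O)c1O | intermediate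
9 | 6-bromo-2-ethoxy-1,3-benzodioxol-4-ol (racemic acetal carbon) | CCOC1Oc2cc(Br)cc(O)c2O1 | intermediate
10 | 4-[(6-bromo-2-ethoxy-1,3-benzodioxol-4-yl)oxy]benzaldehyde (A–B bromide) | CCOC1Oc2cc(Br)cc(Oc3ccc(C=O)cc3)c2O1 | intermediate
11 | 2-fluorophenol | Oc1ccccc1F | starting material
12 | 1-fluoro-2-(methoxymethoxy)benzene | COCOc1ccccc1F | intermediate
13 | 2-fluoro-3-(methoxymethoxy)phenyllithium | [Li]c1cccc(OCOC)c1F | intermediate
14 | 2-fluoro-3-(methoxymethoxy)benzaldehyde | COCOc1cccc(C=O)c1F | intermediate
15 | 3-bromophenol | Oc1cccc(Br)c1 | starting material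
16 | 2-(3-bromophenoxy)-3-(methoxymethoxy)benzaldehyde | COCOc1cccc(C=O)c1Oc1cccc(Br)c1 | intermediate
17 | potassium vinyltrifluoroborate | [K+].F[B-](F)(F)C=C | starting material
18 | 2-(3-ethenylphenoxy)-3-(methoxymethoxy)benzaldehyde (C–D styrene) | COCOc1cccc(C=O)c1Oc1cccc(C=C)c1 | intermediate
19 | 9-BBN adduct of 18: ArD–CH2CH2–B(9-BBN), ArC–CH2O–B(9-BBN) | COCOc1cccc(COB2C3CCCC2CCC3)c1Oc1cccc(CCB2C3CCCC2CCC3)c1 | intermediate
20 | 9-BBN borinate of reduced 10: ArB–CH2O–B(9-BBN), ring A bromide | CCOC1Oc2cc(Br)cc(Oc3ccc(COB4C5CCCC4CCC5)cc3)c2O1 | intermediate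
21 | seco-diol (ArB–CH2OH and ArC–CH2OH, A–D bibenzyl bridge in place) | CCOC1Oc2cc(CCc3cccc(Oc4c(CO)cccc4OCOC)c3)cc(Oc3ccc(CO)cc3)c2O1 | intermediate
22 | ring-B monotosylate of 21 | CCOC1Oc2cc(CCc3cccc(Oc4c(CO)cccc4OCOC)c3)cc(Oc3ccc(COS(=O)(=O)c4ccc(C)cc4)cc3)c2O1 | intermediate
23 | ring-C monotosylate of 21 | CCOC1Oc2cc(CCc3cccc(Oc4c(COS(=O)(=O)c5ccc(C)cc5)cccc4OCOC)c3)cc(Oc3ccc(CO)cc3)c2O1 | intermediate
24 | protected 19-membered macrocyclic dibenzyl ether | CCOC1Oc2cc3cc(c2O1)Oc1ccc(cc1)COCc1cccc(OCOC)c1Oc1cccc(c1)CC3 | intermediate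
25 | 19-membered macrocyclic dibenzyl ether triphenol | Oc1cc2cc(c1O)Oc1ccc(cc1)COCc1cccc(O)c1Oc1cccc(c1)CC2 | intermediate
26 | trilithium triphenoxide of 25 | [Li+].[Li+].[Li+].[O-]c1cc2cc(c1[O-])Oc1ccc(cc1)COCc1cccc([O-])c1Oc1cccc(c1)CC2 | intermediate
27 | (R)-ring-B α-lithio ether of 26 (ligand-bound) | [Li+].[Li+].[Li+].[O-]c1cc2cc(c1[O-])Oc1ccc(cc1)[C@@H]([Li])OCc1cccc([O-])c1Oc1cccc(c1)CC2 | intermediate
28 | CNP0356934.1, 18-membered bis(bibenzyl), (S)-ArB–CH(OH)–CH2–ArC | Oc1cc2cc(c1O)Oc1ccc(cc1)[C@@H](O)Cc1cccc(O)c1Oc1cccc(c1)CC2 | target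

**Totals:** 13 steps in all. The longest linear sequence is 8 steps, either 5→6→8→9→10→21→24→25→28 or 11→12→14→16→18→21→24→25→28.

**Steps most likely to fail**

*Step 13 (proposed new step).* The risks are poor ee in the presence of three lithium phenoxides, insolubility of the polyanion, and a leak to the ring-C carbanion.
- The fallback uses known chemistry only. It sets out from 18 and 10 and comes back at 28.
- 18 alone is treated with 2.2 equiv 9-BBN, which gives 19. Residual B–H is destroyed with aq K3PO4 before 10 and PdCl2(dppf) are added, so the ring-B aldehyde survives and the coupling gives the hydroxy aldehyde F1.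
- Appel bromination (CBr4, PPh3, 2,6-lutidine) gives the benzylic bromide aldehyde F2.
- Slow addition of F2 to SmI2 (cat. NiI2, THF, high dilution) closes the 18-membered ring by an intramolecular Barbier reaction and gives the racemic protected macrocyclic carbinol F3.
- Buffered Dess–Martin oxidation gives the protected macrocyclic deoxybenzoin F4.
- 3 M HCl–THF removes both acetal groups at the acid-stable ketone stage and gives the triphenol ketone F5.
- Noyori–Ikariya transfer hydrogenation with RuCl[(S,S)-TsDPEN](p-cymene) in HCO2H–Et3N delivers (S)-28.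

*Step 11.* The risks are oligomers and bis-tosylation in the one-pot closure.
- The fallback closes the ring at a different bond. It sets out from 18 and 10 and comes back at 24.
- NaBH4 reduces 18 to the styrenyl benzylic alcohol F6, and PPh3/NCS converts it into the benzylic chloride F7.
- NaBH4 reduces 10 to the bromo benzylic alcohol F8.
- NaH/DMF (cat. Bu4NI) joins F8 and F7 intermolecularly to give the open-chain dibenzyl ether F9.
- 9-BBN gives the B-alkyl borane F10. This is added slowly to PdCl2(dppf)/Cs2CO3 in aq DMF–THF (1 mM), and the intramolecular B-alkyl Suzuki macrocyclisation gives 24.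

*Step 7.* The risk is that OMOM-directed lithiation at the oxygen-adjacent site competes.
- The fallback changes the directing strategy from ligand control to steric blocking. It sets out from 11 and comes back at 14.
- TIPSCl/imidazole gives the silyl ether F11, whose bulk shields the O-adjacent position.
- s-BuLi (THF, −78 °C) therefore removes only the H next to F and gives the aryllithium F12.
- DMF (2) gives the silyloxy aldehyde F13, and TBAF gives 2-fluoro-3-hydroxybenzaldehyde F14.
- MOMCl/i-Pr2NEt gives 14.

**Further compounds**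
F1 | step 13 | hydroxy aldehyde (ArC–CH2OH, ArB–CHO, bridge in place) | CCOC1Oc2cc(CCc3cccc(Oc4c(CO)cccc4OCOC)c3)cc(Oc3ccc(C=O)cc3)c2O1
F2 | step 13 | benzylic bromide aldehyde (ArC–CH2Br, ArB–CHO) | CCOC1Oc2cc(CCc3cccc(Oc4c(CBr)cccc4OCOC)c3)cc(Oc3ccc(C=O)cc3)c2O1
F3 | step 13 | racemic protected 18-membered macrocyclic carbinol | CCOC1Oc2cc3cc(c2O1)Oc1ccc(cc1)C(O)Cc1cccc(OCOC)c1Oc1cccc(c1)CC3
F4 | step 13 | protected 18-membered macrocyclic deoxybenzoin | CCOC1Oc2cc3cc(c2O1)Oc1ccc(cc1)C(=O)Cc1cccc(OCOC)c1Oc1cccc(c1)CC3
F5 | step 13 | triphenol macrocyclic ketone | Oc1cc2cc(c1O)Oc1ccc(cc1)C(=O)Cc1cccc(O)c1Oc1cccc(c1)CC2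
F6 | step 11 | [2-(3-ethenylphenoxy)-3-(methoxymethoxy)phenyl]methanol | COCOc1cccc(CO)c1Oc1cccc(C=C)c1
F7 | step 11 | 1-(chloromethyl)-2-(3-ethenylphenoxy)-3-(methoxymethoxy)benzene | COCOc1cccc(CCl)c1Oc1cccc(C=C)c1
F8 | step 11 | {4-[(6-bromo-2-ethoxy-1,3-benzodioxol-4-yl)oxy]phenyl}methanol | CCOC1Oc2cc(Br)cc(Oc3ccc(CO)cc3)c2O1
F9 | step 11 | open-chain dibenzyl ether (ring A bromide, ring D vinyl) | CCOC1Oc2cc(Br)cc(Oc3ccc(COCc4cccc(OCOC)c4Oc4cccc(C=C)c4)cc3)c2O1
F10 | step 11 | B-alkyl-9-BBN adduct of F9 | CCOC1Oc2cc(Br)cc(Oc3ccc(COCc4cccc(OCOC)c4Oc4cccc(CCB5C6CCCC5CCC6)c4)cc3)c2O1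
F11 | step 7 | (2-fluorophenoxy)triisopropylsilane | CC(C)[Si](Oc1ccccc1F)(C(C)C)C(C)C
F12 | step 7 | 2-fluoro-3-(triisopropylsilyloxy)phenyllithium | [Li]c1cccc(O[Si](C(C)C)(C(C)C)C(C)C)c1F
F13 | step 7 | 2-fluoro-3-(triisopropylsilyloxy)benzaldehyde | CC(C)[Si](Oc1cccc(C=O)c1F)(C(C)C)C(C)C
F14 | step 7 | 2-fluoro-3-hydroxybenzaldehyde | Oc1cccc(C=O)c1F
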